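**Strategy.** The 3,4-diarylchroman is disconnected across ring A. O1 and C4 sit on the neighbouring carbons C8a and C4a, so the bonds O1–C8a and C4–C4a can both come from one aryne inserted into the benzylic C–O bond of a 2,3-diaryloxetane. This one operation builds the pyran ring, attaches ring A and sets C4 trans to the C3 aryl group. The precursor is an oxetane carrying the 2-benzyloxy-4,5-dimethoxyphenyl group at C3 (fixed by an Evans aldol) and the benzyl-protected second isoflavan at C2. The aryne carries the future C7 benzyloxy group and a removable chlorine that steers the oxygen to the correct carbon.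

Key step: step 22

**Remarks on the chemistry**
- Assumption: 1, 6, 9, 21, 26 and 34 are taken as commercial; 1 is otherwise one para-bromination away from 2-hydroxy-4-methoxybenzaldehyde.
- Opposite auxiliaries are used on purpose. Enolate alkylation (chelated) and boron aldol (non-chelated) transfer chirality in opposite senses, so the (R)-oxazolidinone sets C3 of the second chroman and the (S)-oxazolidinone sets C3 of the first.
- The formyl group of 20 enters through a bromine handle, because electrophilic formylation of the finished second chroman would not distinguish its two resorcinol-type rings.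
- The syn-aldol gives the cis-oxetane; the configuration at oxetane C2 is lost in step 22 and does not matter.
- The CIP descriptor at C4 reads R in 43 and 44 and S in 45 only because chlorine raises the priority of C4a; the 3,4-trans geometry is the same.

**Route**

Step 1
Reactants: 1 5-bromo-2-hydroxy-4-methoxybenzaldehyde
Product: 2 2-(benzyloxy)-5-bromo-4-methoxybenzaldehyde
Conditions: BnBr, K2CO3, DMF, 60 °C
Reagents that add atoms: benzyl bromide, BrCc1ccccc1
Why: Williamson etherification of the ortho-phenol is routine and masks this hydroxyl as a hydrogenolysable benzyl ether.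

Step 2
Reactants: 2 2-(benzyloxy)-5-bromo-4-methoxybenzaldehyde
Product: 3 1-(benzyloxy)-4-bromo-5-methoxy-2-(2-methoxyethenyl)benzene (E/Z mixture)
Conditions: Ph3P(CH2OMe)Cl, KOC(CH3)3, THF, 0 °C → rt
Reagents that add atoms: (methoxymethyl)triphenylphosphonium chloride, COC[P+](c1ccccc1)(c1ccccc1)c1ccccc1.[Cl-]
Why: Wittig methoxymethylenation adds the one carbon needed for the arylacetic acid, and both alkene isomers should hydrolyse to the same aldehyde.

Step 3
Reactants: 3 1-(benzyloxy)-4-bromo-5-methoxy-2-(2-methoxyethenyl)benzene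
Product: 5 2-[2-(benzyloxy)-5-bromo-4-methoxyphenyl]acetic acid, via arylacetaldehyde 4 (not isolated)
Conditions: aq HCl, THF, 50 °C; then NaH2PO4, 2-methyl-2-butene, NaClO2, t-BuOH/H2O, 0 °C → rt
Reagents that add atoms: water, O; sodium chlorite, [Na+].[O-]Cl=O
Why: Acid hydrolysis of the enol ether releases the arylacetaldehyde, which is oxidised at once by Pinnick oxidation with an alkene scavenger for hypochlorite, so the self-condensing aldehyde is never stored.

Step 4
Reactants: 5 2-[2-(benzyloxy)-5-bromo-4-methoxyphenyl]acetic acid; 6 (R)-4-benzyl-2-oxazolidinone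
Product: 8 (R)-4-benzyl-3-{2-[2-(benzyloxy)-5-bromo-4-methoxyphenyl]acetyl}oxazolidin-2-one, via mixed pivalic anhydride 7 (not isolated)
Conditions: t-BuCOCl, Et3N, THF, −20 °C; then 6, LiCl, rt
Reagents that add atoms: none
Why: N-acylation of the oxazolidinone through the mixed pivalic anhydride with LiCl and Et3N is a standard way to make Evans imides from arylacetic acids without strong base.

Step 5
Reactants: 9 4-(benzyloxy)-2-hydroxybenzaldehyde
Product: 10 4-(benzyloxy)-2-[(triisopropylsilyl)oxy]benzaldehyde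
Conditions: i-Pr3SiCl, imidazole, DMF, rt
Reagents that add atoms: chlorotriisopropylsilane, CC(C)[Si](Cl)(C(C)C)C(C)C
Why: Silylation of the phenol gives a hindered aryl silyl ether that should resist silyl migration in step 6 and is later cleaved by fluoride beside benzyl ethers.

Step 6
Reactants: 10 4-(benzyloxy)-2-[(triisopropylsilyl)oxy]benzaldehyde
Product: 11 {4-(benzyloxy)-2-[(triisopropylsilyl)oxy]phenyl}methanol
Conditions: NaBH4, MeOH/THF, 0 °C
Reagents that add atoms: none
Why: Borohydride reduction of the aldehyde leaves the aryl silyl ether and the benzyl ether untouched.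

Step 7
Reactants: 11 {4-(benzyloxy)-2-[(triisopropylsilyl)oxy]phenyl}methanol
Product: 12 4-(benzyloxy)-1-(bromomethyl)-2-[(triisopropylsilyl)oxy]benzene
Conditions: CBr4, PPh3, CH2Cl2, 0 °C; used directly
Reagents that add atoms: carbon tetrabromide, BrC(Br)(Br)Br
Why: Appel bromination converts the benzylic alcohol to the bromide under neutral conditions that avoid HBr and spare the silyl ether.

Step 8
Reactants: 8 (R)-4-benzyl-3-{2-[2-(benzyloxy)-5-bromo-4-methoxyphenyl]acetyl}oxazolidin-2-one; 12 4-(benzyloxy)-1-(bromomethyl)-2-[(triisopropylsilyl)oxy]benzene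
Product: 14 (R)-4-benzyl-3-{(2R)-2-[2-(benzyloxy)-5-bromo-4-methoxyphenyl]-3-[4-(benzyloxy)-2-(triisopropylsilyloxy)phenyl]propanoyl}oxazolidin-2-one, via sodium enolate 13 (not isolated)
Conditions: NaN(SiMe3)2, THF, −78 °C; then 12, −78 → −30 °C
Reagents that add atoms: none
Why: Evans asymmetric alkylation, in which the chelated (Z)-sodium enolate is benzylated on the face opposite the auxiliary benzyl group, so the (R)-auxiliary sets the (R) carbon that becomes C3 of the second chroman.

Step 9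
Reactants: 14 (R)-4-benzyl-3-{(2R)-2-[2-(benzyloxy)-5-bromo-4-methoxyphenyl]-3-[4-(benzyloxy)-2-(triisopropylsilyloxy)phenyl]propanoyl}oxazolidin-2-one
Product: 15 (2R)-2-[2-(benzyloxy)-5-bromo-4-methoxyphenyl]-3-[4-(benzyloxy)-2-(triisopropylsilyloxy)phenyl]propan-1-ol
Conditions: LiBH4, H2O (1 equiv), Et2O, 0 °C
Reagents that add atoms: none
Why: Reductive cleavage of the imide with LiBH4 should give the primary alcohol and the recoverable auxiliary without epimerising the α-aryl stereocentre.

Step 10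
Reactants: 15 (2R)-2-[2-(benzyloxy)-5-bromo-4-methoxyphenyl]-3-[4-(benzyloxy)-2-(triisopropylsilyloxy)phenyl]propan-1-ol
Product: 18 (3R)-7-(benzyloxy)-3-[2-(benzyloxy)-5-bromo-4-methoxyphenyl]chroman, via mesylate 16 (not isolated), via phenoxide 17 (not isolated)
Conditions: MsCl, Et3N, CH2Cl2, 0 °C; then Bu4NF, THF, rt
Reagents that add atoms: none
Why: After mesylation, fluoride cleaves the aryl silyl ether and the phenoxide closes the pyran ring by intramolecular Williamson etherification (6-exo-tet), which does not touch the stereocentre.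

Step 11
Reactants: 18 (3R)-7-(benzyloxy)-3-[2-(benzyloxy)-5-bromo-4-methoxyphenyl]chroman
Product: 20 4-(benzyloxy)-5-[(3R)-7-(benzyloxy)chroman-3-yl]-2-methoxybenzaldehyde, via aryllithium 19 (not isolated)
Conditions: n-BuLi, THF, −78 °C; DMF, −78 → 0 °C; then H2O
Reagents that add atoms: N,N-dimethylformamide, CN(C)C=O
Why: Bromine–lithium exchange and formylation with DMF place the aldehyde exactly where the bromine was, independent of the relative reactivity of the two electron-rich rings.

Step 12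
Reactants: 21 2-hydroxy-4,5-dimethoxybenzaldehyde
Product: 22 2-(benzyloxy)-4,5-dimethoxybenzaldehyde
Conditions: BnBr, K2CO3, DMF, 60 °C
Reagents that add atoms: benzyl bromide, BrCc1ccccc1
Why: Williamson etherification protects the phenol as the benzyl ether that is removed in the last step.

Step 13
Reactants: 22 2-(benzyloxy)-4,5-dimethoxybenzaldehyde
Product: 23 1-(benzyloxy)-4,5-dimethoxy-2-(2-methoxyethenyl)benzene (E/Z mixture)
Conditions: Ph3P(CH2OMe)Cl, KOC(CH3)3, THF, 0 °C → rt
Reagents that add atoms: (methoxymethyl)triphenylphosphonium chloride, COC[P+](c1ccccc1)(c1ccccc1)c1ccccc1.[Cl-]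
Why: Wittig methoxymethylenation homologates the aldehyde by one carbon as in step 2.

Step 14
Reactants: 23 1-(benzyloxy)-4,5-dimethoxy-2-(2-methoxyethenyl)benzene
Product: 25 2-[2-(benzyloxy)-4,5-dimethoxyphenyl]acetic acid, via arylacetaldehyde 24 (not isolated)
Conditions: aq HCl, THF, 50 °C; then NaH2PO4, 2-methyl-2-butene (large excess), NaClO2, t-BuOH/H2O, 0 °C → rt
Reagents that add atoms: water, O; sodium chlorite, [Na+].[O-]Cl=O
Why: Enol ether hydrolysis followed directly by Pinnick oxidation gives the arylacetic acid, with the excess alkene protecting the trioxygenated ring from hypochlorite.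

Step 15
Reactants: 25 2-[2-(benzyloxy)-4,5-dimethoxyphenyl]acetic acid; 26 (S)-4-benzyl-2-oxazolidinone
Product: 28 (S)-4-benzyl-3-{2-[2-(benzyloxy)-4,5-dimethoxyphenyl]acetyl}oxazolidin-2-one, via mixed pivalic anhydride 27 (not isolated)
Conditions: t-BuCOCl, Et3N, THF, −20 °C; then 26, LiCl, rt
Reagents that add atoms: none
Why: The same mixed-anhydride N-acylation as in step 4 gives the Evans imide needed for the aldol.

Step 16
Reactants: 28 (S)-4-benzyl-3-{2-[2-(benzyloxy)-4,5-dimethoxyphenyl]acetyl}oxazolidin-2-one; 20 4-(benzyloxy)-5-[(3R)-7-(benzyloxy)chroman-3-yl]-2-methoxybenzaldehyde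
Product: 30 (4S)-4-benzyl-3-[(2S,3S)-2-[2-(benzyloxy)-4,5-dimethoxyphenyl]-3-{4-(benzyloxy)-5-[(3R)-7-(benzyloxy)chroman-3-yl]-2-methoxyphenyl}-3-hydroxypropanoyl]oxazolidin-2-one, via boron enolate 29 (not isolated)
Conditions: n-Bu2BOTf, i-Pr2NEt, CH2Cl2, 0 °C; 20 (limiting), −78 → 0 °C; then pH 7 buffer, MeOH, H2O2, 0 °C
Reagents that add atoms: none
Why: Evans syn-aldol, in which the (Z)-dibutylboron enolate adds through a Zimmerman–Traxler chair with the auxiliary dipole opposed, giving the (2S,3S) adduct whose α-carbon has the configuration required for C3 of the first chroman.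

Step 17
Reactants: 30 the syn-aldol adduct
Product: 31 (1S,2R)-2-[2-(benzyloxy)-4,5-dimethoxyphenyl]-1-{4-(benzyloxy)-5-[(3R)-7-(benzyloxy)chroman-3-yl]-2-methoxyphenyl}propane-1,3-diol
Conditions: LiBH4, MeOH (1 equiv), THF, 0 °C
Reagents that add atoms: none
Why: Reductive removal of the auxiliary with LiBH4 gives the 1,3-diol and leaves both stereocentres untouched.

Step 18
Reactants: 31 the (1S,2R)-1,3-diol
Product: 33 (2S,3R)-3-[2-(benzyloxy)-4,5-dimethoxyphenyl]-2-{4-(benzyloxy)-5-[(3R)-7-(benzyloxy)chroman-3-yl]-2-methoxyphenyl}oxetane (2,3-cis), via monotosylate 32 (not isolated)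
Conditions: n-BuLi (1 equiv), THF, 0 °C; TsCl (1 equiv); n-BuLi (1 equiv), 0 → 45 °C; purification on Et3N-deactivated silica
Reagents that add atoms: none
Why: One-pot Williamson oxetane synthesis, in which the less hindered primary alkoxide is tosylated and the secondary lithium alkoxide then displaces the tosylate (4-exo-tet) with retention at both centres, the tight lithium ion pair being chosen to disfavour Grob fragmentation.

Step 19
Reactants: 34 4-(benzyloxy)phenol
Product: 35 4-(benzyloxy)-2-chlorophenol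
Conditions: SO2Cl2 (1 equiv), i-Bu2NH (cat.), toluene, 0 °C → rt
Reagents that add atoms: sulfuryl chloride, ClS(Cl)(=O)=O
Why: Amine-catalysed chlorination with sulfuryl chloride is ortho-selective for phenols (electrophilic aromatic substitution) and the para position is blocked.

Step 20
Reactants: 35 4-(benzyloxy)-2-chlorophenol
Product: 36 4-(benzyloxy)-2-bromo-6-chlorophenol
Conditions: NBS, i-Pr2NH (cat.), CH2Cl2, 0 °C
Reagents that add atoms: N-bromosuccinimide, O=C1CCC(=O)N1Br
Why: Amine-catalysed NBS bromination (electrophilic aromatic substitution) should take the remaining position ortho to the hydroxyl.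

Step 21
Reactants: 36 4-(benzyloxy)-2-bromo-6-chlorophenol
Product: 39 4-(benzyloxy)-2-chloro-6-(trimethylsilyl)phenyl trifluoromethanesulfonate, via silyl ether 37 (not isolated), via lithium phenoxide 38 (not isolated)
Conditions: (Me3Si)2NH, THF, 65 °C, volatiles removed; n-BuLi, THF, −78 °C; Tf2O, −78 → 0 °C
Reagents that add atoms: hexamethyldisilazane, C[Si](C)(C)N[Si](C)(C)C; trifluoromethanesulfonic anhydride, O=S(=O)(OS(=O)(=O)C(F)(F)F)C(F)(F)F
Why: O-silylation, bromine–lithium exchange with 1,3 O→C silyl shift (retro-Brook rearrangement) and triflation of the phenoxide is the standard route to ortho-silylaryl triflates, and bromine exchanges far faster than chlorine.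

Step 22
Reactants: 33 the cis-2,3-diaryloxetane; 39 4-(benzyloxy)-2-chloro-6-(trimethylsilyl)phenyl trifluoromethanesulfonate
Product: 43 (3R,4R)-7-(benzyloxy)-3-[2-(benzyloxy)-4,5-dimethoxyphenyl]-4-{4-(benzyloxy)-5-[(3R)-7-(benzyloxy)chroman-3-yl]-2-methoxyphenyl}-5-chlorochroman (3,4-trans), via aryne 40 (not isolated), via oxetanium zwitterion 41 (not isolated), via ring-opened zwitterion 42 (not isolated)
Conditions: CsF, 18-crown-6, toluene/DME (3:1), 25 → 40 °C; 39 added slowly
Reagents that add atoms: none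
Why: Proposed new method: fluoride releases the aryne, the strained and most Lewis-basic oxetane oxygen adds to the aryne carbon remote from chlorine (the developing aryl anion is stabilised next to the C–Cl bond), and the O-aryl oxetanium ion opens at its benzylic carbon, stabilised by the ortho-methoxy and para-benzyloxy groups, before the aryl anion captures the cation to form C4–C4a. The closest known chemistry is aryne insertion into the benzylic C–O bond of aryl epoxides to give 2,3-dihydrobenzofurans and the three-component opening of cyclic ethers by arynes. The pyran ring closes in a six-membered mode (6-exo-trig onto the exocyclically delocalised benzylic cation) after O1–C8a has formed intermolecularly. C4 is the one new stereocentre and is controlled by C3: the aryl anion should approach the planar cation anti to the C3 aryl group, so either oxetane epimer converges on the 3,4-trans product. The step needs regioselectivity on the aryne (secured by the chlorine, which outweighs the remote benzyloxy group), chemoselectivity for the oxetane oxygen over the aryl ethers (ring strain and basicity) and benzylic rather than CH2–O cleavage (the electron-rich aryl group). Slow aryne generation in a non-acidic medium is chosen so that the zwitterion is not protonated.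

Step 23
Reactants: 43 the 5-chloro tetrabenzyl ether
Product: 45 (3R,4S)-3-(2-hydroxy-4,5-dimethoxyphenyl)-4-{4-hydroxy-5-[(3R)-7-hydroxychroman-3-yl]-2-methoxyphenyl}chroman-7-ol (target), via chloro tetraphenol 44 (not isolated)
Conditions: H2 (1 atm), Pd/C, THF/MeOH, rt; then Et3N, H2, rt
Reagents that add atoms: none
Why: Hydrogenolysis over Pd/C cleaves the four aryl benzyl ethers and, once Et3N is added, the aryl chloride (hydrodechlorination), the amine being withheld at first because nitrogen bases slow O-debenzylation.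

**Compound list**

1 | 5-bromo-2-hydroxy-4-methoxybenzaldehyde | COc1cc(O)c(C=O)cc1Br | starting material
2 | 2-(benzyloxy)-5-bromo-4-methoxybenzaldehyde | COc1cc(OCc2ccccc2)c(C=O)cc1Br | intermediate
3 | 1-(benzyloxy)-4-bromo-5-methoxy-2-(2-methoxyethenyl)benzene (E/Z) | COC=Cc1cc(Br)c(OC)cc1OCc1ccccc1 | intermediate
4 | 2-[2-(benzyloxy)-5-bromo-4-methoxyphenyl]acetaldehyde | O=CCc1cc(Br)c(OC)cc1OCc1ccccc1 | intermediate
5 | 2-[2-(benzyloxy)-5-bromo-4-methoxyphenyl]acetic acid | OC(=O)Cc1cc(Br)c(OC)cc1OCc1ccccc1 | intermediate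
6 | (R)-4-benzyl-2-oxazolidinone | O=C1N[C@H](Cc2ccccc2)CO1 | starting material
7 | mixed anhydride of 5 and pivalic acid | CC(C)(C)C(=O)OC(=O)Cc1cc(Br)c(OC)cc1OCc1ccccc1 | intermediate
8 | (R)-4-benzyl-3-{2-[2-(benzyloxy)-5-bromo-4-methoxyphenyl]acetyl}oxazolidin-2-one | COc1cc(OCc2ccccc2)c(CC(=O)N2[C@H](Cc3ccccc3)COC2=O)cc1Br | intermediate
9 | 4-(benzyloxy)-2-hydroxybenzaldehyde | O=Cc1ccc(OCc2ccccc2)cc1O | starting material
10 | 4-(benzyloxy)-2-[(triisopropylsilyl)oxy]benzaldehyde | O=Cc1ccc(OCc2ccccc2)cc1O[Si](C(C)C)(C(C)C)C(C)C | intermediate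
11 | {4-(benzyloxy)-2-[(triisopropylsilyl)oxy]phenyl}methanol | OCc1ccc(OCc2ccccc2)cc1O[Si](C(C)C)(C(C)C)C(C)C | intermediate
12 | 4-(benzyloxy)-1-(bromomethyl)-2-[(triisopropylsilyl)oxy]benzene | BrCc1ccc(OCc2ccccc2)cc1O[Si](C(C)C)(C(C)C)C(C)C | intermediate
13 | sodium (Z)-enolate of 8 | [Na+].[O-]/C(=C\c1cc(Br)c(OC)cc1OCc1ccccc1)N1[C@H](Cc2ccccc2)COC1=O | intermediate
14 | (R)-4-benzyl-3-{(2R)-2-[2-(benzyloxy)-5-bromo-4-methoxyphenyl]-3-[4-(benzyloxy)-2-(triisopropylsilyloxy)phenyl]propanoyl}oxazolidin-2-one | COc1cc(OCc2ccccc2)c([C@@H](Cc2ccc(OCc3ccccc3)cc2O[Si](C(C)C)(C(C)C)C(C)C)C(=O)N2[C@H](Cc3ccccc3)COC2=O)cc1Br | intermediate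
15 | (2R)-2-[2-(benzyloxy)-5-bromo-4-methoxyphenyl]-3-[4-(benzyloxy)-2-(triisopropylsilyloxy)phenyl]propan-1-ol | COc1cc(OCc2ccccc2)c([C@@H](Cc2ccc(OCc3ccccc3)cc2O[Si](C(C)C)(C(C)C)C(C)C)CO)cc1Br | intermediate
16 | methanesulfonate of 15 | COc1cc(OCc2ccccc2)c([C@@H](Cc2ccc(OCc3ccccc3)cc2O[Si](C(C)C)(C(C)C)C(C)C)COS(C)(=O)=O)cc1Br | intermediate
17 | tetrabutylammonium phenoxide from 16 after desilylation | COc1cc(OCc2ccccc2)c([C@@H](Cc2ccc(OCc3ccccc3)cc2[O-])COS(C)(=O)=O)cc1Br.CCCC[N+](CCCC)(CCCC)CCCC | intermediate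
18 | (3R)-7-(benzyloxy)-3-[2-(benzyloxy)-5-bromo-4-methoxyphenyl]chroman | COc1cc(OCc2ccccc2)c([C@@H]2COc3cc(OCc4ccccc4)ccc3C2)cc1Br | intermediate
19 | aryllithium from 18 (lithium in place of bromine) | [Li]c1cc([C@@H]2COc3cc(OCc4ccccc4)ccc3C2)c(OCc2ccccc2)cc1OC | intermediate
20 | 4-(benzyloxy)-5-[(3R)-7-(benzyloxy)chroman-3-yl]-2-methoxybenzaldehyde | COc1cc(OCc2ccccc2)c([C@@H]2COc3cc(OCc4ccccc4)ccc3C2)cc1C=O | intermediate
21 | 2-hydroxy-4,5-dimethoxybenzaldehyde | COc1cc(O)c(C=O)cc1OC | starting material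
22 | 2-(benzyloxy)-4,5-dimethoxybenzaldehyde | COc1cc(OCc2ccccc2)c(C=O)cc1OC | intermediate
23 | 1-(benzyloxy)-4,5-dimethoxy-2-(2-methoxyethenyl)benzene (E/Z) | COC=Cc1cc(OC)c(OC)cc1OCc1ccccc1 | intermediate
24 | 2-[2-(benzyloxy)-4,5-dimethoxyphenyl]acetaldehyde | O=CCc1cc(OC)c(OC)cc1OCc1ccccc1 | intermediate
25 | 2-[2-(benzyloxy)-4,5-dimethoxyphenyl]acetic acid | OC(=O)Cc1cc(OC)c(OC)cc1OCc1ccccc1 | intermediate
26 | (S)-4-benzyl-2-oxazolidinone | O=C1N[C@@H](Cc2ccccc2)CO1 | starting material
27 | mixed anhydride of 25 and pivalic acid | CC(C)(C)C(=O)OC(=O)Cc1cc(OC)c(OC)cc1OCc1ccccc1 | intermediate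
28 | (S)-4-benzyl-3-{2-[2-(benzyloxy)-4,5-dimethoxyphenyl]acetyl}oxazolidin-2-one | COc1cc(OCc2ccccc2)c(CC(=O)N2[C@@H](Cc3ccccc3)COC2=O)cc1OC | intermediate
29 | (Z)-dibutylboron enolate of 28 | CCCCB(CCCC)O/C(=C\c1cc(OC)c(OC)cc1OCc1ccccc1)N1[C@@H](Cc2ccccc2)COC1=O | intermediate
30 | (4S)-4-benzyl-3-[(2S,3S)-2-[2-(benzyloxy)-4,5-dimethoxyphenyl]-3-{4-(benzyloxy)-5-[(3R)-7-(benzyloxy)chroman-3-yl]-2-methoxyphenyl}-3-hydroxypropanoyl]oxazolidin-2-one | COc1cc(OCc2ccccc2)c([C@@H]([C@H](O)c2cc([C@@H]3COc4cc(OCc5ccccc5)ccc4C3)c(OCc3ccccc3)cc2OC)C(=O)N2[C@@H](Cc3ccccc3)COC2=O)cc1OC | intermediate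
31 | (1S,2R)-2-[2-(benzyloxy)-4,5-dimethoxyphenyl]-1-{4-(benzyloxy)-5-[(3R)-7-(benzyloxy)chroman-3-yl]-2-methoxyphenyl}propane-1,3-diol | COc1cc(OCc2ccccc2)c([C@@H]([C@H](O)c2cc([C@@H]3COc4cc(OCc5ccccc5)ccc4C3)c(OCc3ccccc3)cc2OC)CO)cc1OC | intermediate
32 | (2R,3S)-2-[2-(benzyloxy)-4,5-dimethoxyphenyl]-3-{4-(benzyloxy)-5-[(3R)-7-(benzyloxy)chroman-3-yl]-2-methoxyphenyl}-3-hydroxypropyl 4-methylbenzenesulfonate | COc1cc(OCc2ccccc2)c([C@@H]([C@H](O)c2cc([C@@H]3COc4cc(OCc5ccccc5)ccc4C3)c(OCc3ccccc3)cc2OC)COS(=O)(=O)c2ccc(C)cc2)cc1OC | intermediate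
33 | (2S,3R)-3-[2-(benzyloxy)-4,5-dimethoxyphenyl]-2-{4-(benzyloxy)-5-[(3R)-7-(benzyloxy)chroman-3-yl]-2-methoxyphenyl}oxetane (2,3-cis) | COc1cc(OCc2ccccc2)c([C@@H]2CO[C@@H]2c2cc([C@@H]3COc4cc(OCc5ccccc5)ccc4C3)c(OCc3ccccc3)cc2OC)cc1OC | intermediate
34 | 4-(benzyloxy)phenol | Oc1ccc(OCc2ccccc2)cc1 | starting material
35 | 4-(benzyloxy)-2-chlorophenol | Oc1ccc(OCc2ccccc2)cc1Cl | intermediate
36 | 4-(benzyloxy)-2-bromo-6-chlorophenol | Oc1c(Cl)cc(OCc2ccccc2)cc1Br | intermediate
37 | [4-(benzyloxy)-2-bromo-6-chlorophenoxy]trimethylsilane | C[Si](C)(C)Oc1c(Cl)cc(OCc2ccccc2)cc1Br | intermediate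
38 | lithium 4-(benzyloxy)-2-chloro-6-(trimethylsilyl)phenoxide | [Li+].[O-]c1c(Cl)cc(OCc2ccccc2)cc1[Si](C)(C)C | intermediate
39 | 4-(benzyloxy)-2-chloro-6-(trimethylsilyl)phenyl trifluoromethanesulfonate | C[Si](C)(C)c1cc(OCc2ccccc2)cc(Cl)c1OS(=O)(=O)C(F)(F)F | intermediate
40 | 5-(benzyloxy)-3-chloro-1,2-didehydrobenzene (aryne) | ClC1=CC(OCc2ccccc2)=CC#C1 | intermediate
41 | O-aryl oxetanium aryl anion zwitterion from 33 and 40 | COc1cc(OCc2ccccc2)c([C@@H]2C[O+](c3cc(OCc4ccccc4)cc(Cl)[c-]3)[C@@H]2c2cc([C@@H]3COc4cc(OCc5ccccc5)ccc4C3)c(OCc3ccccc3)cc2OC)cc1OC | intermediate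
42 | ring-opened benzylic cation aryl anion zwitterion | COc1cc(OCc2ccccc2)c([C@H](COc2cc(OCc3ccccc3)cc(Cl)[c-]2)[CH+]c2cc([C@@H]3COc4cc(OCc5ccccc5)ccc4C3)c(OCc3ccccc3)cc2OC)cc1OC | intermediate
43 | (3R,4R)-7-(benzyloxy)-3-[2-(benzyloxy)-4,5-dimethoxyphenyl]-4-{4-(benzyloxy)-5-[(3R)-7-(benzyloxy)chroman-3-yl]-2-methoxyphenyl}-5-chlorochroman (3,4-trans) | COc1cc(OCc2ccccc2)c([C@@H]2COc3cc(OCc4ccccc4)cc(Cl)c3[C@H]2c2cc([C@@H]3COc4cc(OCc5ccccc5)ccc4C3)c(OCc3ccccc3)cc2OC)cc1OC | intermediate
44 | (3R,4R)-5-chloro-3-(2-hydroxy-4,5-dimethoxyphenyl)-4-{4-hydroxy-5-[(3R)-7-hydroxychroman-3-yl]-2-methoxyphenyl}chroman-7-ol (3,4-trans) | COc1cc(O)c([C@@H]2COc3cc(O)cc(Cl)c3[C@H]2c2cc([C@@H]3COc4cc(O)ccc4C3)c(O)cc2OC)cc1OC | intermediate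
45 | (3R,4S)-3-(2-hydroxy-4,5-dimethoxyphenyl)-4-{4-hydroxy-5-[(3R)-7-hydroxychroman-3-yl]-2-methoxyphenyl}chroman-7-ol | COc1cc(O)c([C@@H]2COc3cc(O)ccc3[C@H]2c2cc([C@@H]3COc4cc(O)ccc4C3)c(O)cc2OC)cc1OC | target

**Step count.** 23 steps in total. The longest linear sequence is 13 steps (1–4, 8–11, 16–18, 22, 23).

**Steps most likely to fail**

1. Step 22 (proposed new method). The aryl anion of the zwitterion may be quenched by proton transfer, the benzylic cation may lose the C3 proton before the C–C bond forms, the oxygen may add to the wrong aryne carbon, or the closure may show poor facial selectivity next to the peri chlorine. The fallback uses known chemistry, sets out from diol 31 and rejoins the route at 45. Mitsunobu etherification of the primary hydroxyl of 31 with commercial 3-(benzyloxy)phenol (PPh3, DIAD, THF) should give the hydroxy aryl ether F1. BF3·OEt2 in CH2Cl2 at low temperature then ionises the benzylic alcohol, and the tethered ring closes para to its benzyloxy group (intramolecular Friedel–Crafts alkylation, trans under the same C3 control) to the chlorine-free tetrabenzyl ether F2. Hydrogenolysis of F2 (H2, Pd/C) gives 45.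

2. Step 18. The alkoxide of the monotosylate may undergo Grob-type fragmentation back to aldehyde 20 and a styrene instead of the 4-exo-tet closure. The fallback sets out from 31 and returns at 33: cyclodehydration under Mitsunobu conditions (PPh3, DIAD, toluene), in which the primary oxyphosphonium ion is displaced by the neutral secondary hydroxyl, so that no free alkoxide and no sulfonate are involved.

3. Step 23. Hydrogenolysis of the C–Cl bond on the electron-rich, peri-substituted ring may stall, or debenzylation may stop once chloride and amine poison the catalyst. The fallback sets out from 43 and returns at 45 by separating the two tasks. Non-reductive debenzylation with BCl3 and pentamethylbenzene (CH2Cl2, −78 °C) gives 44, now isolated. A dedicated transfer hydrodechlorination (Pd/C, HCO2NH4, MeOH, reflux) then gives 45.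

**Further compounds**

F1 | step 22 | (1S,2R)-2-[2-(benzyloxy)-4,5-dimethoxyphenyl]-1-{4-(benzyloxy)-5-[(3R)-7-(benzyloxy)chroman-3-yl]-2-methoxyphenyl}-3-[3-(benzyloxy)phenoxy]propan-1-ol | COc1cc(OCc2ccccc2)c([C@H](COc2cccc(OCc3ccccc3)c2)[C@H](O)c2cc([C@@H]3COc4cc(OCc5ccccc5)ccc4C3)c(OCc3ccccc3)cc2OC)cc1OC
F2 | step 22 | (3R,4S)-7-(benzyloxy)-3-[2-(benzyloxy)-4,5-dimethoxyphenyl]-4-{4-(benzyloxy)-5-[(3R)-7-(benzyloxy)chroman-3-yl]-2-methoxyphenyl}chroman (3,4-trans) | COc1cc(OCc2ccccc2)c([C@@H]2COc3cc(OCc4ccccc4)ccc3[C@H]2c2cc([C@@H]3COc4cc(OCc5ccccc5)ccc4C3)c(OCc3ccccc3)cc2OC)cc1OC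
F0 | step 18 | none | none
F0 | step 23 | none | none
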